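**Retrosynthetic overview**
- Ring C is opened at C8a–O1: the flavanone comes from an (S)-β-hydroxy ketone with bromine at C8a, closed by copper-catalysed intramolecular O-arylation that leaves C2 untouched.
- Ring A is disconnected at C4a–C5 and C8–C8a: a Diels–Alder reaction with loss of methanol joins a 4-prenyl 1,1,3-trioxygenated diene (C5 to C8) and a chiral 1-bromoalk-1-yn-3-one (C4a, C8a).
- Feature used: ring A carries oxygen at C5 and C7, the prenyl group at C8 and the acyl carbon at C4a, which is the pattern such a diene and an acetylenic ketone give. The alkyne bromine ends at C8a alone, so ring C can close in one direction only and no 6-/8-prenyl ambiguity arises.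
- Diene from methyl acetoacetate and prenyl bromide (3 steps); bromoynone from ethyl 3-(4-methoxyphenyl)-3-oxopropanoate, with C2 set by asymmetric transfer hydrogenation (5 steps).
- Ring order: ring B is bought, ring A is formed by cycloaddition (step 9), ring C by C–O coupling (step 11).

Key step: step 9

Remark: the diene is used as the 3Z isomer (C5 chain outside), the one able to reach the s-cis conformation; the geometry at C1 and the two sp3 centres of the cycloadduct vanish on aromatisation and the latter are left undefined.

**Step 1**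
Reactants: 1 methyl acetoacetate; 2 prenyl bromide (1-bromo-3-methylbut-2-ene)
Product: 4 methyl 7-methyl-3-oxooct-6-enoate, via dilithium dianion 3 (not isolated)
Conditions: LiN(iPr)2 (2.1 equiv), THF, 0 °C; then 2 (1.0 equiv), 0 °C to rt; aq HCl
Reagents that add atoms: none
Why: The terminal (γ) carbanion of the 1,3-dianion is its most nucleophilic site, so SN2 attack on the primary allylic bromide should give γ-alkylation only (dianion alkylation of a β-keto ester).

**Step 2**
Reactants: 4 methyl 7-methyl-3-oxooct-6-enoate
Product: 6 methyl (E)-3-methoxy-7-methylocta-2,6-dienoate, via dimethyl ketal 5 (not isolated)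
Conditions: HC(OMe)3 (2 equiv), MeOH, p-TsOH (2 mol %), rt; then slow removal of volatiles at reduced pressure (≤60 °C)
Reagents that add atoms: trimethyl orthoformate, COC(OC)OC
Why: Acid-catalysed ketalisation followed by loss of methanol should give the conjugated enol ether as its more stable E isomer, and a catalytic sulfonic acid near room temperature should leave the trisubstituted alkene alone.

**Step 3**
Reactants: 6 methyl (E)-3-methoxy-7-methylocta-2,6-dienoate
Product: 8 (1Z,3Z)-1,3-dimethoxy-7-methyl-1-(trimethylsilyloxy)octa-1,3,6-triene, via lithium dienolate 7 (not isolated)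
Conditions: LiN(iPr)2 (1.1 equiv), THF, −78 °C; Me3SiCl (1.3 equiv), −78 °C to rt; pentane, filtration; used crude at once
Reagents that add atoms: chlorotrimethylsilane, C[Si](C)(C)Cl
Why: Kinetic γ-deprotonation of the β-methoxy enoate (the C4 methylene lies cis to the ester carbonyl that guides the amide base) gives the extended dienolate, which the oxophilic silyl chloride should trap at oxygen as the silyl ketene acetal, with the C4 chain expected trans to C2 to avoid allylic strain.

**Step 4**
Reactants: 9 ethyl 3-(4-methoxyphenyl)-3-oxopropanoate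
Product: 10 ethyl (S)-3-hydroxy-3-(4-methoxyphenyl)propanoate
Conditions: RuCl[(S,S)-TsDPEN](p-cymene) (1 mol %), HCO2H–Et3N (5:2), 30–40 °C
Reagents that add atoms: none
Why: In this Noyori–Ikariya asymmetric transfer hydrogenation, Ru–H and N–H add across the aryl ketone through a six-membered transition state whose face is fixed by the CH–π contact between the cymene ligand and the anisyl ring, so the (S,S) catalyst should give the (S)-benzylic alcohol, the future C2.

**Step 5**
Reactants: 10 ethyl (S)-3-hydroxy-3-(4-methoxyphenyl)propanoate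
Product: 11 ethyl (S)-3-(tert-butyldimethylsilyloxy)-3-(4-methoxyphenyl)propanoate
Conditions: TBSCl, imidazole, DMF, rt
Reagents that add atoms: tert-butyldimethylsilyl chloride, CC(C)(C)[Si](C)(C)Cl
Why: Imidazole-promoted O-silylation of the secondary alcohol does not touch the C–O bond at the stereocentre, and the ether blocks retro-aldol and elimination in the basic steps that follow.

**Step 6**
Reactants: 11 ethyl (S)-3-(tert-butyldimethylsilyloxy)-3-(4-methoxyphenyl)propanoate
Product: 12 (S)-3-(tert-butyldimethylsilyloxy)-N-methoxy-3-(4-methoxyphenyl)-N-methylpropanamide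
Conditions: MeNH(OMe)·HCl (1.6 equiv), iPrMgCl (3.1 equiv), THF, −20 to 0 °C
Reagents that add atoms: N,O-dimethylhydroxylamine hydrochloride, CNOC.Cl
Why: The chloromagnesium amide of N,O-dimethylhydroxylamine, made in the flask, should acylate on the ethyl ester at low temperature (direct ester aminolysis), conditions under which β-silyloxy esters do not eliminate.

**Step 7**
Reactants: 12 (S)-3-(tert-butyldimethylsilyloxy)-N-methoxy-3-(4-methoxyphenyl)-N-methylpropanamide; 13 trimethylsilylacetylene
Product: 15 (S)-5-(tert-butyldimethylsilyloxy)-5-(4-methoxyphenyl)-1-(trimethylsilyl)pent-1-yn-3-one, via lithium trimethylsilylacetylide 14 (not isolated)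
Conditions: 13 (1.5 equiv), n-BuLi (1.4 equiv), THF, −78 °C; then 12, −78 to 0 °C; aq NH4Cl
Reagents that add atoms: none
Why: In this Weinreb ketone synthesis the acetylide adds once to give a chelated tetrahedral adduct that collapses to the ynone only on quench, and the weakly basic acetylide should leave the β-silyloxy group in place.

**Step 8**
Reactants: 15 (S)-5-(tert-butyldimethylsilyloxy)-5-(4-methoxyphenyl)-1-(trimethylsilyl)pent-1-yn-3-one
Product: 16 (S)-1-bromo-5-(tert-butyldimethylsilyloxy)-5-(4-methoxyphenyl)pent-1-yn-3-one
Conditions: NBS (1.15 equiv), AgNO3 (10 mol %), acetone, rt, dark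
Reagents that add atoms: N-bromosuccinimide, O=C1CCC(=O)N1Br
Why: Silver-catalysed bromodesilylation converts the alkynylsilane into a silver acetylide that NBS brominates at carbon, a neutral reaction that should spare the silyl ether, the ketone and the anisyl ring.

**Step 9 (key step)**
Reactants: 8 (1Z,3Z)-1,3-dimethoxy-7-methyl-1-(trimethylsilyloxy)octa-1,3,6-triene; 16 (S)-1-bromo-5-(tert-butyldimethylsilyloxy)-5-(4-methoxyphenyl)pent-1-yn-3-one
Product: 19 (S)-1-[2-bromo-6-hydroxy-4-methoxy-3-(3-methylbut-2-enyl)phenyl]-3-(tert-butyldimethylsilyloxy)-3-(4-methoxyphenyl)propan-1-one, via cycloadduct 17 (not isolated), via aryl trimethylsilyl ether 18 (not isolated)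
Conditions: 8 (1.5 equiv), toluene, 0 to 45 °C; then 0.1 M aq HCl, THF, 0 °C (brief)
Reagents that add atoms: none
Why: The electron-rich diene and the electron-poor alkyne should combine in an asynchronous normal-demand Diels–Alder reaction in which the prenyl-bearing C4 terminus of 8 (largest HOMO coefficient) bonds to the bromine-bearing β-carbon of 16 (largest LUMO coefficient) and the ketene acetal carbon C1 bonds to the α-carbon, giving the 1-methoxy-1-silyloxycyclohexa-2,5-diene 17. Ionisation of the acetal C–OMe bond and loss of the doubly allylic, vinylogously acidic C–H then expel methanol (1,4-elimination) to give the aryl silyl ether 18, which the acidic work-up hydrolyses to the hydrogen-bonded phenol 19. The closest known reaction type is the cycloaddition of 1,1,3-trioxygenated silyl ketene acetal dienes with acetylenic ketones and halogenated dienophiles, followed by eliminative aromatisation to resorcinol derivatives. Ring A closes by an intermolecular [4+2] cycloaddition that forms C4a–C5 and C8–C8a together, so no exo or endo cyclisation mode is involved, and no new stereocentre survives: the two sp3 carbons of 17 become aromatic and the S carbinol centre is a spectator under these neutral conditions. The step needs regioselectivity, secured by the match of the most nucleophilic diene terminus with the β-carbon of the ynone (the bromine does not override the ketone, and the linear alkyne keeps this hindered terminus accessible), and it needs loss of methanol in preference to silanol, secured by the more basic methoxy oxygen of the mixed acetal; the bromide thus ends at C8a only.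

**Step 10**
Reactants: 19 (S)-1-[2-bromo-6-hydroxy-4-methoxy-3-(3-methylbut-2-enyl)phenyl]-3-(tert-butyldimethylsilyloxy)-3-(4-methoxyphenyl)propan-1-one
Product: 20 (S)-1-[2-bromo-6-hydroxy-4-methoxy-3-(3-methylbut-2-enyl)phenyl]-3-hydroxy-3-(4-methoxyphenyl)propan-1-one
Conditions: Bu4NF, AcOH (1:1), THF, 0 °C to rt
Reagents that add atoms: none
Why: Fluoride cleaves the Si–O bond under acetic acid buffering, so neither base-induced retro-aldol or E1cB dehydration of the new β-hydroxy ketone nor acid ionisation of the 4-methoxybenzylic C–O bond should occur, and the S centre stays as set.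

**Step 11**
Reactants: 20 (S)-1-[2-bromo-6-hydroxy-4-methoxy-3-(3-methylbut-2-enyl)phenyl]-3-hydroxy-3-(4-methoxyphenyl)propan-1-one
Product: 21 flowerine, (2S)-5-hydroxy-7-methoxy-2-(4-methoxyphenyl)-8-(3-methylbut-2-enyl)-2,3-dihydro-4H-chromen-4-one
Conditions: CuI (10 mol %), 3,4,7,8-tetramethyl-1,10-phenanthroline (20 mol %), Cs2CO3 (2.5 equiv), toluene, 80 °C; then aq NH4Cl
Reagents that add atoms: none
Why: In this Ullmann-type intramolecular C–O coupling the phenanthroline-ligated monovalent copper alkoxide of the secondary alcohol should insert into the C8a–Br bond (activated by the ortho ketone) and close six-membered ring C by reductive elimination; the carbinol C–O bond is never broken, so C2 keeps its S configuration, and the 5-phenoxide formed first lowers the acidity of the C3 methylene, which should hold back retro-aldol, dehydration and chalcone ring-opening.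

**Compound list**
1 | methyl acetoacetate | COC(=O)CC(C)=O | starting material
2 | prenyl bromide (1-bromo-3-methylbut-2-ene) | CC(C)=CCBr | starting material
3 | dilithium dianion of methyl acetoacetate (formed in the flask) | [Li+].[Li+].C=C([O-])C=C([O-])OC | intermediate
4 | methyl 7-methyl-3-oxooct-6-enoate | COC(=O)CC(=O)CCC=C(C)C | intermediate
5 | methyl 3,3-dimethoxy-7-methyloct-6-enoate (formed in the flask) | COC(=O)CC(OC)(OC)CCC=C(C)C | intermediate
6 | methyl (E)-3-methoxy-7-methylocta-2,6-dienoate | COC(=O)/C=C(/OC)CCC=C(C)C | intermediate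
7 | lithium dienolate of 6 (formed in the flask) | [Li+].CO/C([O-])=C/C(OC)=C/CC=C(C)C | intermediate
8 | (1Z,3Z)-1,3-dimethoxy-7-methyl-1-(trimethylsilyloxy)octa-1,3,6-triene | CO/C(O[Si](C)(C)C)=C/C(OC)=C/CC=C(C)C | intermediate
9 | ethyl 3-(4-methoxyphenyl)-3-oxopropanoate | CCOC(=O)CC(=O)c1ccc(OC)cc1 | starting material
10 | ethyl (S)-3-hydroxy-3-(4-methoxyphenyl)propanoate | COc1ccc([C@@H](O)CC(=O)OCC)cc1 | intermediate
11 | ethyl (S)-3-(tert-butyldimethylsilyloxy)-3-(4-methoxyphenyl)propanoate | COc1ccc([C@@H](O[Si](C)(C)C(C)(C)C)CC(=O)OCC)cc1 | intermediate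
12 | (S)-3-(tert-butyldimethylsilyloxy)-N-methoxy-3-(4-methoxyphenyl)-N-methylpropanamide | COc1ccc([C@@H](O[Si](C)(C)C(C)(C)C)CC(=O)N(C)OC)cc1 | intermediate
13 | trimethylsilylacetylene | C#C[Si](C)(C)C | starting material
14 | lithium trimethylsilylacetylide (formed in the flask) | [Li]C#C[Si](C)(C)C | intermediate
15 | (S)-5-(tert-butyldimethylsilyloxy)-5-(4-methoxyphenyl)-1-(trimethylsilyl)pent-1-yn-3-one | COc1ccc([C@@H](O[Si](C)(C)C(C)(C)C)CC(=O)C#C[Si](C)(C)C)cc1 | intermediate
16 | (S)-1-bromo-5-(tert-butyldimethylsilyloxy)-5-(4-methoxyphenyl)pent-1-yn-3-one | COc1ccc([C@@H](O[Si](C)(C)C(C)(C)C)CC(=O)C#CBr)cc1 | intermediate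
17 | (3S)-1-[2-bromo-4,6-dimethoxy-3-(3-methylbut-2-enyl)-6-(trimethylsilyloxy)cyclohexa-1,4-dien-1-yl]-3-(tert-butyldimethylsilyloxy)-3-(4-methoxyphenyl)propan-1-one (cycloadduct, ring centres undefined, formed in the flask) | COc1ccc([C@@H](O[Si](C)(C)C(C)(C)C)CC(=O)C2=C(Br)C(CC=C(C)C)C(OC)=CC2(OC)O[Si](C)(C)C)cc1 | intermediate
18 | (S)-1-[2-bromo-4-methoxy-3-(3-methylbut-2-enyl)-6-(trimethylsilyloxy)phenyl]-3-(tert-butyldimethylsilyloxy)-3-(4-methoxyphenyl)propan-1-one (formed in the flask) | COc1ccc([C@@H](O[Si](C)(C)C(C)(C)C)CC(=O)c2c(O[Si](C)(C)C)cc(OC)c(CC=C(C)C)c2Br)cc1 | intermediate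
19 | (S)-1-[2-bromo-6-hydroxy-4-methoxy-3-(3-methylbut-2-enyl)phenyl]-3-(tert-butyldimethylsilyloxy)-3-(4-methoxyphenyl)propan-1-one | COc1ccc([C@@H](O[Si](C)(C)C(C)(C)C)CC(=O)c2c(O)cc(OC)c(CC=C(C)C)c2Br)cc1 | intermediate
20 | (S)-1-[2-bromo-6-hydroxy-4-methoxy-3-(3-methylbut-2-enyl)phenyl]-3-hydroxy-3-(4-methoxyphenyl)propan-1-one | COc1ccc([C@@H](O)CC(=O)c2c(O)cc(OC)c(CC=C(C)C)c2Br)cc1 | intermediate
21 | flowerine, (2S)-5-hydroxy-7-methoxy-2-(4-methoxyphenyl)-8-(3-methylbut-2-enyl)-2,3-dihydro-4H-chromen-4-one | COc1ccc([C@@H]2CC(=O)c3c(O)cc(OC)c(CC=C(C)C)c3O2)cc1 | target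

**Step count**
Total: 11 steps (3 to the diene, 5 to the bromoynone, 3 after convergence).
Longest linear sequence: 8 steps (steps 4 to 11, from ethyl 3-(4-methoxyphenyl)-3-oxopropanoate).

**Steps most likely to fail**

1. Step 9 (key step). Cycloaddition at the substituted, more hindered diene terminus may be too slow, so that conjugate addition with loss of bromide (alkynyl transfer) or hydrolytic decay of the silyl ketene acetal takes over. The fallback sets out from 16 and returns at 19; it takes the prenyl group off the diene and brings it in later. Commercial methyl (E)-3-methoxybut-2-enoate is converted (LiN(iPr)2, Me3SiCl, THF, −78 °C) into the unsubstituted 1,3-dimethoxy-1-(trimethylsilyloxy)buta-1,3-diene F1, the best-studied diene of this class. Its cycloaddition to 16 and the same work-up should give the des-prenyl bromoketone F2 with the same regiochemistry. O-Prenylation of the chelated phenol with 2 (K2CO3, acetone, 50 °C) gives the aryl prenyl ether F3. A Eu(fod)3-catalysed para-Claisen–Cope rearrangement (CHCl3, 60 °C) should then carry the prenyl group through the free ortho carbon to the carbon para to oxygen, the future C8, giving 19. The positional outcome of this rearrangement would have to be checked at that point.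

2. Step 11. Under carbonate at 80 °C the β-hydroxy ketone may undergo retro-aldol cleavage or dehydration before the C–O bond forms, or the flavanone may ring-open to the chalcone and lose its configuration. The fallback sets out from 19 and returns at 21; it takes the ketone out of play during the coupling. NaBH4 (MeOH–THF, 0 °C to rt) should reduce 19 to the benzylic alcohol F4 (both epimers at the new carbinol, which is oxidised again later). Bu4NF (THF, rt) removes the silyl group to give the bromo triol F5. The same CuI–phenanthroline–Cs2CO3 closure on this non-enolisable substrate should give the flavan-4-ol F6 with C2 unchanged, and MnO2 (CH2Cl2, rt) oxidises the benzylic alcohol to 21 under neutral conditions.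

3. Step 3. Deprotonation may give the C3=C4 isomer with the chain inside, which has no accessible s-cis conformer, or silylation may occur at carbon; acid-induced addition to the prenyl alkene in step 2 would feed the same shortage of usable diene. The fallback sets out from 4 and returns at 19; it makes the diene as its bis-silyl analogue without the acidic enol ether formation. Me3SiCl–Et3N (CH2Cl2, rt) converts 4 into the silyl enol ether F7, and LiN(iPr)2 then Me3SiCl (THF, −78 °C) gives the 1-methoxy-1,3-bis(trimethylsilyloxy)triene F8, a more nucleophilic diene class routinely prepared with an alkyl group at C4. Cycloaddition with 16 and acidic work-up should give the resorcinol bromoketone F9. Methylation of the non-chelated hydroxyl para to the ketone (MeI 1.05 equiv, K2CO3, acetone, rt; the hydrogen-bonded ortho hydroxyl is left) gives 19.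

**Further compounds**
F1 | step 9 | (Z)-1,3-dimethoxy-1-(trimethylsilyloxy)buta-1,3-diene | CO/C(O[Si](C)(C)C)=C/C(OC)=C
F2 | step 9 | (S)-1-(2-bromo-6-hydroxy-4-methoxyphenyl)-3-(tert-butyldimethylsilyloxy)-3-(4-methoxyphenyl)propan-1-one | COc1ccc([C@@H](O[Si](C)(C)C(C)(C)C)CC(=O)c2c(O)cc(OC)cc2Br)cc1
F3 | step 9 | (S)-1-[2-bromo-4-methoxy-6-(3-methylbut-2-enyloxy)phenyl]-3-(tert-butyldimethylsilyloxy)-3-(4-methoxyphenyl)propan-1-one | COc1ccc([C@@H](O[Si](C)(C)C(C)(C)C)CC(=O)c2c(OCC=C(C)C)cc(OC)cc2Br)cc1
F4 | step 11 | (3S)-1-[2-bromo-6-hydroxy-4-methoxy-3-(3-methylbut-2-enyl)phenyl]-3-(tert-butyldimethylsilyloxy)-3-(4-methoxyphenyl)propan-1-ol (both C1 epimers) | COc1ccc([C@@H](O[Si](C)(C)C(C)(C)C)CC(O)c2c(O)cc(OC)c(CC=C(C)C)c2Br)cc1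
F5 | step 11 | (1S)-3-[2-bromo-6-hydroxy-4-methoxy-3-(3-methylbut-2-enyl)phenyl]-1-(4-methoxyphenyl)propane-1,3-diol (both C3 epimers) | COc1ccc([C@@H](O)CC(O)c2c(O)cc(OC)c(CC=C(C)C)c2Br)cc1
F6 | step 11 | (2S)-7-methoxy-2-(4-methoxyphenyl)-8-(3-methylbut-2-enyl)chromane-4,5-diol (both C4 epimers) | COc1ccc([C@@H]2CC(O)c3c(O)cc(OC)c(CC=C(C)C)c3O2)cc1
F7 | step 3 | methyl (Z)-7-methyl-3-(trimethylsilyloxy)octa-2,6-dienoate | COC(=O)/C=C(\O[Si](C)(C)C)CCC=C(C)C
F8 | step 3 | (1Z,3Z)-1-methoxy-7-methyl-1,3-bis(trimethylsilyloxy)octa-1,3,6-triene | CO/C(O[Si](C)(C)C)=C/C(O[Si](C)(C)C)=C/CC=C(C)C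
F9 | step 3 | (S)-1-[2-bromo-4,6-dihydroxy-3-(3-methylbut-2-enyl)phenyl]-3-(tert-butyldimethylsilyloxy)-3-(4-methoxyphenyl)propan-1-one | COc1ccc([C@@H](O[Si](C)(C)C(C)(C)C)CC(=O)c2c(O)cc(O)c(CC=C(C)C)c2Br)cc1
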